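## Analysis of the target

Kazinol H (20) is a flavan. Ring A (the benzo ring) and ring C (O1–C2–C3–C4–C4a–C8a) form the chroman, ring B is the aryl group on C2, and ring B carries a fused 2,2-dimethyl-2H-pyran (ring D) across C3'–C4'. The only stereocentre is C2 (S); it is benzylic to ring B and bonded to O1, and there is no second centre to relate it to. Ring A carries a hydroxyl at C7 and a 1,1-dimethylallyl group at C6; ring B carries a prenyl group at C2' and a hydroxyl at C5'. The sensitive features are the two free phenols, four alkenes of different substitution (which rule out hydrogenation and strong electrophiles), the acid-labile ring D, and the C6 side chain, which can cyclise onto the C7 phenol under acid. The C2–O1 bond is also a para-alkoxybenzylic ether (O on C4'), so it can ionise and racemise under strong acid. The difficulty is that C4 is a bare methylene with no carbonyl handle, ring B is pentasubstituted, the two five-carbon groups have opposite connectivity, and O1 sits on C8a, meta to the C7 hydroxyl. The strategy rests on one feature: C4 is a benzylic methylene on C4a, and C4a is para to the C7 hydroxyl with C6 ortho to it. Ring A can therefore enter as a 4-iodo-2-(1,1-dimethylallyl)phenol, C4–C4a can be made by sp3–sp2 coupling, and the para relationship later lets the phenol be dearomatised at C4a so that C8a becomes an electrophilic carbon for O1.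

## Retrosynthetic reasoning

**C8a–O1 and the aromaticity of ring A (20 ⇒ 19 ⇒ 18 ⇒ 17).** Phenol 20 is traced to the bicyclic enone 19, in which C4a carries a methoxy group and C8a is sp3; loss of the methoxy group and the C8a hydrogen, then tautomerisation, restores the arene. Enone 19 comes from the dienone alcohol 18 by 6-exo conjugate addition of the C2 hydroxyl to C8a, and 18 is the desilylated form of the para-quinol ether 17. The cut is made here because C8a cannot be oxygenated by substitution chemistry (it is meta to the phenol), whereas in the dienone it is a β-carbon. The C2–O bond is never broken, so the configuration is carried through. The forward reaction has to add at C8a rather than at C5, and the acid used for aromatisation has to spare ring D, both side chains and the benzylic ether.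

**C4a–OMe (17 ⇒ 16).** The methoxy group at C4a comes from oxidative dearomatisation of the para-alkylphenol 16 with a trivalent iodine oxidant in an alcohol solvent. This only works if ring A holds the sole free phenol. The C5' oxygen is therefore carried as a triisopropylsilyl ether, which also survives the base of the coupling, and the C2 oxygen as a triethylsilyl ether; both leave together under fluoride.

**C4–C4a, the key disconnection (16 ⇒ 15 + 4; 15 ⇒ 14).** Cutting C4–C4a divides the molecule into a chiral ring B unit with three carbons (C2, C3, C4) and an achiral ring A phenol. C4 has no heteroatom, so an sp3–sp2 cross-coupling is the natural way to make the bond. The alkylborane 15 comes from the vinyl group of the allylic silyl ether 14, and the aryl partner is iodophenol 4. The forward reaction needs hydroboration of the monosubstituted alkene of 14 in the presence of the prenyl and ring D alkenes, and the vinyl group of 4 must not meet the borane.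

**C2–C3 and the stereocentre (14 ⇒ 13 ⇒ 12).** The allylic ether 14 is the silyl ether of alcohol 13, which comes from aldehyde 12 by catalytic enantioselective addition of a vinylzinc reagent. This sets C2 on a simple aldehyde, before the fragments are joined, and brings in C3 and C4 as the alkene needed for the key step.

**C2'–prenyl (12 ⇒ 10 + 11).** The prenyl group is attached by Stille coupling of bromide 10 with stannane 11. The bromine is present from the first starting material and marks C2' throughout, so no regiochemical decision is needed on the pentasubstituted ring.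

**Ring D (10 ⇒ 9 ⇒ 8 ⇒ 6 + 7; 6 ⇒ 5).** The pyran ring is opened to the aryl propargyl ether 9. Its rearrangement can reach only one ortho carbon, because the other bears the silyloxy group and the para carbon bears the formyl group. Ether 9 is the silyl ether of 8, which comes from catechol 6 and chloride 7 by alkylation of the more acidic hydroxyl (para to the formyl group). Catechol 6 is obtained from 5 by cleavage of both methyl ethers, done at the outset while no alkene or silyl group is present.

**C6–quaternary carbon (4 ⇒ 3 ⇒ 1 + 2).** The 1,1-dimethylallyl group comes from the aromatic Claisen shift of prenyl ether 3, made from 1 and 2. Phenol 1 is symmetrical and para-blocked, so the shift has a single regiochemical outcome.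

## Alternatives that were turned down

**Alternative 1:** Rings A and C are disconnected together (C4a–C5, C7–C8, C4a–C8a, C6–C7), leading back to the acyclic diazo dienone A1, which carries the C2 oxygen as an ethynyl ether. In the forward step, visible light triggers a Wolff shift of A1. The resulting ketene adds across the tethered alkyne, and 4π opening followed by 6π closure gives A2, the 5'-O-tert-butyldimethylsilyl ether of 20.
- For: all six carbons of ring A and the C8a–O1 bond arrive in one operation, with the substitution pattern fixed by connectivity. The C7 phenol is formed free, and neither an aromatic Claisen shift nor an oxidation of an advanced phenol is needed. On regiochemical certainty of ring A and on ring-forming economy this alternative is stronger than the chosen route.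
- Against: A1 combines a diazo ketone, a dienone and an alkynyl ether of a secondary para-alkoxybenzylic alcohol. Such ethers rearrange or fragment under mild heating, so the stereocentre would sit on the least stable group of the molecule. Making that ether needs strong base, which the diazo ketone and enone do not tolerate. Ring D is photolabile, and the ketene has four other alkenes to add to.
- Step economy: A1 needs the ring B aldehyde plus roughly eight further steps, which is longer than the twelve steps proposed here.
- What the chosen strategy offers in its place: stable, storable fragments and a union of a well-established reaction class, with the risk lying in chemoselectivity and not in the survival of the substrate.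

**Alternative 2:** The bond from C6 to the quaternary carbon is made on a non-aromatic ring A. The prenyl β-keto ester A3 is heated; its enol undergoes a [3,3] Carroll shift with allyl inversion and loses CO2 to give the hexahydrochromenone A4, and ring A is aromatised afterwards.
- For: the position of the reverse-prenyl group is dictated by the ester, independent of any ortho/para preference, and the sigmatropic shift guarantees the 1,1-dimethylallyl connectivity. In principle this is as reliable as the Claisen shift used here, and it would be the better choice for a ring A without symmetry.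
- Against: that advantage is not needed here, because the symmetrical phenol 1 gives one Claisen product in two steps. The Carroll shift must form a quaternary carbon on a ring methine at high temperature, where plain decarboxylation competes. A4 is a vinylogous ester of a para-alkoxybenzylic alcohol and is prone to ionise at C2. The late dehydrogenation (quinone oxidants or palladium) threatens ring D, the benzylic positions and the terminal alkene. Two stereocentres (C4a, C6) are made only to be destroyed.
- Comparison: A3 needs many more steps than fragments 14 and 4, and the final oxidation is less selective than a phenol-specific trivalent iodine oxidation.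

**Alternative 3:** C2–C1' is disconnected. The ring B arylboronic acid A6 adds 1,4 to chromone A5 under a rhodium catalyst with a chiral bisphosphine, giving the (2S)-flavanone A7 and setting C2 in the fragment union.
- For: this is the most convergent plan. The bond, ring C and the stereocentre are all in place after one catalytic step, and on convergence and on catalytic control of C2 in the union step it is stronger than the chosen strategy.
- Against: A6 is ortho-substituted and electron-rich, so transmetalation is slow and protodeboronation competes. Chromones are sluggish acceptors, and A7 can open by retro-oxa-Michael reaction under the basic conditions and lose enantiopurity. The C4 carbonyl must then be deleted in two or three operations in the presence of four alkenes and a benzylic ether. A5 needs its 1,1-dimethylallyl group on a resorcinol-type ring where two different ortho positions (C6 and C8) compete in the Claisen shift, and ring B would have to be rebuilt as a boronic acid.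
- Comparison: the step count is similar or higher. The chosen route brings C4 in at the correct oxidation level, fixes ring A regiochemistry by symmetry, and keeps C2 in an ether that is configurationally stable, never in a flavanone.

Key step: step 10

Remark on the chemistry: the C5' oxygen is carried as a triisopropylsilyl ether instead of a tert-butyldimethylsilyl ether because aryl tert-butyldimethylsilyl ethers are cleaved by aqueous phosphate at the coupling temperature. Zn(CH=CH2)2 is assumed to be used as a salt-free stock solution prepared beforehand from CH2=CHMgBr and ZnCl2, and 11 is assumed to be bought.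

## Route

**Step 1**
Reactants: 1 4-iodophenol; 2 prenyl bromide (1-bromo-3-methylbut-2-ene)
Product: 3 1-iodo-4-[(3-methylbut-2-en-1-yl)oxy]benzene
Conditions: K2CO3, acetone, reflux
Reagents that add atoms: none
Why: Williamson ether synthesis; the phenoxide displaces the primary allylic bromide at the CH2 terminus (SN2), and the aryl iodide is inert to carbonate.

**Step 2**
Reactants: 3 1-iodo-4-[(3-methylbut-2-en-1-yl)oxy]benzene
Product: 4 4-iodo-2-(2-methylbut-3-en-2-yl)phenol (fragment 2)
Conditions: PhNEt2, 190 °C, sealed tube
Reagents that add atoms: none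
Why: Aromatic Claisen rearrangement; the [3,3] shift bonds the dimethyl-substituted allyl terminus to the ortho carbon with allyl inversion and tautomerisation restores the phenol; the two ortho positions are equivalent, the para position is blocked by iodine, and the basic solvent suppresses acid-catalysed cyclisation of the product to a dihydrobenzofuran.

**Step 3**
Reactants: 5 2-bromo-4,5-dimethoxybenzaldehyde
Product: 6 2-bromo-4,5-dihydroxybenzaldehyde
Conditions: BBr3, CH2Cl2, −78 → 23 °C; H2O
Reagents that add atoms: none
Why: Lewis acid cleavage of aryl methyl ethers (boron coordinates the ether oxygen, bromide removes the methyl group by SN2); it is placed first, while no alkene or silyl ether is present.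

**Step 4**
Reactants: 6 2-bromo-4,5-dihydroxybenzaldehyde; 7 3-chloro-3-methylbut-1-yne
Product: 8 2-bromo-5-hydroxy-4-[(2-methylbut-3-yn-2-yl)oxy]benzaldehyde
Conditions: 1,8-diazabicyclo[5.4.0]undec-7-ene (1.2 equiv), CuCl2·2H2O (cat.), MeCN, 0 °C, argon
Reagents that add atoms: none
Why: Copper-catalysed O-propargylation of a phenol with a tertiary propargylic chloride (copper acetylide, loss of chloride to an allenylidene-type electrophile, attack of phenoxide at the tertiary carbon); the hydroxyl para to the formyl group is the more acidic, so with one equivalent of 7 the monophenoxide at that oxygen should be alkylated selectively.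

**Step 5**
Reactants: 8 2-bromo-5-hydroxy-4-[(2-methylbut-3-yn-2-yl)oxy]benzaldehyde
Product: 9 2-bromo-4-[(2-methylbut-3-yn-2-yl)oxy]-5-[(triisopropylsilyl)oxy]benzaldehyde
Conditions: (i-Pr)3SiCl, imidazole, DMF, 23 °C
Reagents that add atoms: chlorotriisopropylsilane, CC(C)[Si](Cl)(C(C)C)C(C)C
Why: Standard silylation of the remaining phenol; the triisopropylsilyl ether should withstand the aqueous phosphate of step 10 and keeps ring B non-phenolic during the oxidation of step 11.

**Step 6**
Reactants: 9 2-bromo-4-[(2-methylbut-3-yn-2-yl)oxy]-5-[(triisopropylsilyl)oxy]benzaldehyde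
Product: 10 5-bromo-2,2-dimethyl-8-[(triisopropylsilyl)oxy]-2H-chromene-6-carbaldehyde
Conditions: PhNEt2, 180 °C
Reagents that add atoms: none
Why: Aryl propargyl ether Claisen rearrangement followed by enolisation, [1,5]-hydrogen shift and 6π oxa-electrocyclisation gives the 2,2-dimethyl-2H-chromene (ring D); only the ortho carbon between the ether oxygen and C–Br carries hydrogen, so ring D can close in one direction only.

**Step 7**
Reactants: 10 5-bromo-2,2-dimethyl-8-[(triisopropylsilyl)oxy]-2H-chromene-6-carbaldehyde; 11 tributyl(3-methylbut-2-en-1-yl)stannane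
Product: 12 2,2-dimethyl-5-(3-methylbut-2-en-1-yl)-8-[(triisopropylsilyl)oxy]-2H-chromene-6-carbaldehyde
Conditions: Pd(PPh3)4 (cat.), DMF, 100 °C
Reagents that add atoms: none
Why: Stille coupling; oxidative addition of the electron-poor aryl bromide, allyl transfer from tin and reductive elimination from the less hindered primary allyl terminus should give the linear prenyl arene, and the aldehyde and silyl ether are inert because neither Lewis acid nor fluoride is present.

**Step 8**
Reactants: 12 2,2-dimethyl-5-(3-methylbut-2-en-1-yl)-8-[(triisopropylsilyl)oxy]-2H-chromene-6-carbaldehyde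
Product: 13 (1S)-1-[2,2-dimethyl-5-(3-methylbut-2-en-1-yl)-8-[(triisopropylsilyl)oxy]-2H-chromen-6-yl]prop-2-en-1-ol
Conditions: Zn(CH=CH2)2, (2S)-(−)-3-exo-(morpholino)isoborneol (cat.), toluene–hexane, −30 → 0 °C; aq. NH4Cl
Reagents that add atoms: divinylzinc, C=C[Zn]C=C
Why: Amino alcohol-catalysed enantioselective addition of an alkenylzinc reagent to an aryl aldehyde; the chiral zinc aminoalkoxide binds the aldehyde and a second Zn(CH=CH2)2 and, as in the dialkylzinc additions that this ligand antipode directs to the Si face, should deliver vinyl to the Si face, which gives the S carbinol (O > aryl > vinyl > H).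

**Step 9**
Reactants: 13 (1S)-1-[2,2-dimethyl-5-(3-methylbut-2-en-1-yl)-8-[(triisopropylsilyl)oxy]-2H-chromen-6-yl]prop-2-en-1-ol
Product: 14 triethyl{[(1S)-1-[2,2-dimethyl-5-(3-methylbut-2-en-1-yl)-8-[(triisopropylsilyl)oxy]-2H-chromen-6-yl]prop-2-en-1-yl]oxy}silane (fragment 1)
Conditions: Et3SiCl, imidazole, CH2Cl2, 0 °C
Reagents that add atoms: chlorotriethylsilane, CC[Si](Cl)(CC)CC
Why: Silylation of the secondary alcohol under buffered, non-acidic conditions, which avoids ionisation of the allylic, para-alkoxybenzylic carbinol; the triethylsilyl ether prevents O–H/B–H reaction in step 10 and is removed by fluoride in step 12.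

**Step 10**
Reactants: 14 triethyl{[(1S)-1-[2,2-dimethyl-5-(3-methylbut-2-en-1-yl)-8-[(triisopropylsilyl)oxy]-2H-chromen-6-yl]prop-2-en-1-yl]oxy}silane; 4 4-iodo-2-(2-methylbut-3-en-2-yl)phenol
Product: 16 4-[(3S)-3-[2,2-dimethyl-5-(3-methylbut-2-en-1-yl)-8-[(triisopropylsilyl)oxy]-2H-chromen-6-yl]-3-[(triethylsilyl)oxy]propyl]-2-(2-methylbut-3-en-2-yl)phenol, via B-alkyl-9-borabicyclo[3.3.1]nonane 15 (not isolated)
Conditions: 9-borabicyclo[3.3.1]nonane (0.5 M in THF), THF, 0 → 23 °C; then 3 M aq. K3PO4; then 4, PdCl2[1,1'-bis(diphenylphosphino)ferrocene] (cat.), DMF, 50 °C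
Reagents that add atoms: 9-borabicyclo[3.3.1]nonane, B1C2CCCC1CCC2 (its boron and ring carbons stay in 15 only; 16 keeps one hydrogen)
Why: The borane adds B–H syn across the monosubstituted alkene of 14 with boron on the terminal carbon (the future C4) to give 15, and residual B–H is destroyed by the aqueous phosphate before 4 and the catalyst are added. Zerovalent palladium, formed from the divalent precatalyst, inserts into the C–I bond of 4, the base-activated borate transfers the primary alkyl group to palladium, and reductive elimination forms C4–C4a. The closest known reaction type is the B-alkyl Suzuki–Miyaura coupling of 9-borabicyclo[3.3.1]nonane adducts of protected allylic alcohols with aryl iodides. No ring is closed and no stereocentre is created; the S centre at C2 is a silyl ether two bonds from boron and is not touched. The selectivity needed is hydroboration of the vinyl group in the presence of the trisubstituted prenyl alkene and the conjugated cis-disubstituted alkene of ring D; the steric demand of the bicyclic borane, which reacts far faster with monosubstituted alkenes, should secure it, and the allylic oxygen reinforces terminal attack. The vinyl group of the 1,1-dimethylallyl unit of 4 would also react with the borane, which is why 4 is introduced only after the quench. The wide bite angle of the ferrocenyl bisphosphine favours reductive elimination over β-hydride elimination of the alkylpalladium intermediate, the aryl triisopropylsilyl ether should tolerate the phosphate, and 4 reacts as its phenoxide.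

**Step 11**
Reactants: 16 4-[(3S)-3-[2,2-dimethyl-5-(3-methylbut-2-en-1-yl)-8-[(triisopropylsilyl)oxy]-2H-chromen-6-yl]-3-[(triethylsilyl)oxy]propyl]-2-(2-methylbut-3-en-2-yl)phenol
Product: 17 4-[(3S)-3-[2,2-dimethyl-5-(3-methylbut-2-en-1-yl)-8-[(triisopropylsilyl)oxy]-2H-chromen-6-yl]-3-[(triethylsilyl)oxy]propyl]-4-methoxy-2-(2-methylbut-3-en-2-yl)cyclohexa-2,5-dien-1-one (both configurations at the methoxy-bearing carbon)
Conditions: PhI(OAc)2, MeOH–CH2Cl2, 0 °C
Reagents that add atoms: methanol, CO
Why: Oxidative dearomatisation of a para-alkylphenol with a trivalent iodine reagent; ligand exchange at iodine with the only free phenol and attack of methanol at the para carbon C4a with loss of iodobenzene give the para-quinol methyl ether; the tert-alkyl group shields one ortho position, ring B is masked as ether and silyl ether, and the new C4a centre is removed again in step 12.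

**Step 12**
Reactants: 17 4-[(3S)-3-[2,2-dimethyl-5-(3-methylbut-2-en-1-yl)-8-[(triisopropylsilyl)oxy]-2H-chromen-6-yl]-3-[(triethylsilyl)oxy]propyl]-4-methoxy-2-(2-methylbut-3-en-2-yl)cyclohexa-2,5-dien-1-one
Product: 20 kazinol H, via desilylated dienone diol 18 (not isolated), via bicyclic methoxy enone 19 (not isolated)
Conditions: Bu4NF, THF, 0 °C; aq. NH4Cl work-up; then pyridinium p-toluenesulfonate (cat.), CH2Cl2, 23 °C
Reagents that add atoms: none
Why: Fluoride cleaves both silyl ethers and the C2 alkoxide adds 6-exo-trig to C8a, the β-carbon of the unsubstituted enone arm (the other β-carbon, C5, belongs to the arm whose α-carbon C6 carries the tert-alkyl group and is less electrophilic), with retention at C2 because the C2–O bond is not broken; mild acid then enolises the ketone and expels methanol from C4a through an arenium-type cation, and aromatisation of ring A drives the sequence (oxa-Michael addition followed by acid-promoted eliminative aromatisation).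

## Compound list

1 | 4-iodophenol | Oc1ccc(I)cc1 | starting material
2 | prenyl bromide (1-bromo-3-methylbut-2-ene) | CC(C)=CCBr | starting material
3 | 1-iodo-4-[(3-methylbut-2-en-1-yl)oxy]benzene | CC(C)=CCOc1ccc(I)cc1 | intermediate
4 | 4-iodo-2-(2-methylbut-3-en-2-yl)phenol (fragment 2) | C=CC(C)(C)c1cc(I)ccc1O | intermediate
5 | 2-bromo-4,5-dimethoxybenzaldehyde | COc1cc(Br)c(C=O)cc1OC | starting material
6 | 2-bromo-4,5-dihydroxybenzaldehyde | O=Cc1cc(O)c(O)cc1Br | intermediate
7 | 3-chloro-3-methylbut-1-yne | C#CC(C)(C)Cl | starting material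
8 | 2-bromo-5-hydroxy-4-[(2-methylbut-3-yn-2-yl)oxy]benzaldehyde | O=Cc1cc(O)c(OC(C)(C)C#C)cc1Br | intermediate
9 | 2-bromo-4-[(2-methylbut-3-yn-2-yl)oxy]-5-[(triisopropylsilyl)oxy]benzaldehyde | O=Cc1cc(O[Si](C(C)C)(C(C)C)C(C)C)c(OC(C)(C)C#C)cc1Br | intermediate
10 | 5-bromo-2,2-dimethyl-8-[(triisopropylsilyl)oxy]-2H-chromene-6-carbaldehyde | O=Cc1cc(O[Si](C(C)C)(C(C)C)C(C)C)c2OC(C)(C)C=Cc2c1Br | intermediate
11 | tributyl(3-methylbut-2-en-1-yl)stannane | CCCC[Sn](CCCC)(CCCC)CC=C(C)C | starting material
12 | 2,2-dimethyl-5-(3-methylbut-2-en-1-yl)-8-[(triisopropylsilyl)oxy]-2H-chromene-6-carbaldehyde | O=Cc1cc(O[Si](C(C)C)(C(C)C)C(C)C)c2OC(C)(C)C=Cc2c1CC=C(C)C | intermediate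
13 | (1S)-1-[2,2-dimethyl-5-(3-methylbut-2-en-1-yl)-8-[(triisopropylsilyl)oxy]-2H-chromen-6-yl]prop-2-en-1-ol | C=C[C@H](O)c1cc(O[Si](C(C)C)(C(C)C)C(C)C)c2c(c1CC=C(C)C)C=CC(C)(C)O2 | intermediate
14 | triethyl{[(1S)-1-[2,2-dimethyl-5-(3-methylbut-2-en-1-yl)-8-[(triisopropylsilyl)oxy]-2H-chromen-6-yl]prop-2-en-1-yl]oxy}silane (fragment 1) | C=C[C@H](O[Si](CC)(CC)CC)c1cc(O[Si](C(C)C)(C(C)C)C(C)C)c2c(c1CC=C(C)C)C=CC(C)(C)O2 | intermediate
15 | 9-[(3S)-3-[2,2-dimethyl-5-(3-methylbut-2-en-1-yl)-8-[(triisopropylsilyl)oxy]-2H-chromen-6-yl]-3-[(triethylsilyl)oxy]propyl]-9-borabicyclo[3.3.1]nonane | C1CCC2CCCC1B2CC[C@H](O[Si](CC)(CC)CC)c1cc(O[Si](C(C)C)(C(C)C)C(C)C)c2c(c1CC=C(C)C)C=CC(C)(C)O2 | intermediate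
16 | 4-[(3S)-3-[2,2-dimethyl-5-(3-methylbut-2-en-1-yl)-8-[(triisopropylsilyl)oxy]-2H-chromen-6-yl]-3-[(triethylsilyl)oxy]propyl]-2-(2-methylbut-3-en-2-yl)phenol | C=CC(C)(C)c1cc(CC[C@H](O[Si](CC)(CC)CC)c2cc(O[Si](C(C)C)(C(C)C)C(C)C)c3c(c2CC=C(C)C)C=CC(C)(C)O3)ccc1O | intermediate
17 | 4-[(3S)-3-[2,2-dimethyl-5-(3-methylbut-2-en-1-yl)-8-[(triisopropylsilyl)oxy]-2H-chromen-6-yl]-3-[(triethylsilyl)oxy]propyl]-4-methoxy-2-(2-methylbut-3-en-2-yl)cyclohexa-2,5-dien-1-one (both epimers at the methoxy-bearing carbon) | C=CC(C)(C)C1=CC(OC)(CC[C@H](O[Si](CC)(CC)CC)c2cc(O[Si](C(C)C)(C(C)C)C(C)C)c3c(c2CC=C(C)C)C=CC(C)(C)O3)C=CC1=O | intermediate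
18 | 4-[(3S)-3-hydroxy-3-[8-hydroxy-2,2-dimethyl-5-(3-methylbut-2-en-1-yl)-2H-chromen-6-yl]propyl]-4-methoxy-2-(2-methylbut-3-en-2-yl)cyclohexa-2,5-dien-1-one (both epimers at the methoxy-bearing carbon) | C=CC(C)(C)C1=CC(OC)(CC[C@H](O)c2cc(O)c3c(c2CC=C(C)C)C=CC(C)(C)O3)C=CC1=O | intermediate
19 | (2S)-2-[8-hydroxy-2,2-dimethyl-5-(3-methylbut-2-en-1-yl)-2H-chromen-6-yl]-4a-methoxy-6-(2-methylbut-3-en-2-yl)-2,3,4,4a,8,8a-hexahydro-7H-chromen-7-one (C4a and C8a unassigned, lost on aromatisation) | C=CC(C)(C)C1=CC2(OC)CC[C@@H](c3cc(O)c4c(c3CC=C(C)C)C=CC(C)(C)O4)OC2CC1=O | intermediate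
20 | kazinol H, (2S)-2-[8-hydroxy-2,2-dimethyl-5-(3-methylbut-2-en-1-yl)-2H-chromen-6-yl]-6-(2-methylbut-3-en-2-yl)-3,4-dihydro-2H-chromen-7-ol | C=CC(C)(C)c1cc2c(cc1O)O[C@H](c1cc(O)c3c(c1CC=C(C)C)C=CC(C)(C)O3)CC2 | target

## Step count and least certain steps

Total: 12 steps. Longest linear sequence: 10 steps (steps 3 to 12, from 5 to 20); fragment 2 (steps 1 and 2) joins at step 10.

**Step 10 (key step).** The most likely failure is in the cross-coupling half. Oxidative addition to the electron-rich iodophenoxide may be slow, so protodeboronation or β-hydride elimination of the alkyl group can outrun C–C bond formation. Incomplete quenching of B–H would also let the borane reach the vinyl group of 4, and the basic aqueous medium may partly cleave the aryl silyl ether. The fallback sets out from 15 and 4 and returns to 16 through an organozinc. Oxidation of 15 with NaBO3·4H2O gives the primary alcohol (3S)-3-(ring B aryl)-3-[(triethylsilyl)oxy]propan-1-ol F1, which I2, PPh3 and imidazole convert into the primary iodide F2. Phenol 4 is acetylated (Ac2O, pyridine) to 4-iodo-2-(2-methylbut-3-en-2-yl)phenyl acetate F3. Zinc insertion into F2 (Zn, LiCl, THF) gives the alkylzinc iodide F4, which is joined to F3 by Negishi coupling (Pd(OAc)2, 2-dicyclohexylphosphino-2',6'-dimethoxybiphenyl, THF) to the coupled aryl acetate F5. Methanolysis (K2CO3, MeOH, 0 °C) gives 16. No aqueous base and no free phenol are present during the C–C bond formation.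

**Step 11.** The oxidation may lose chemoselectivity. The electrophilic iodine species can attack the electron-rich ring B or its alkenes, and the oxidised phenol can lose a benzylic proton at C4 instead of capturing methanol at C4a. The fallback avoids dearomatisation altogether; it sets out from 15 and 2 and returns at 20.
- Commercial 3-bromo-4-iodophenol F6 is O-alkylated with 2 (K2CO3, acetone) to 2-bromo-1-iodo-4-[(3-methylbut-2-en-1-yl)oxy]benzene F7.
- Claisen rearrangement (PhNEt2, 190 °C), expected at the less hindered ortho carbon, gives 5-bromo-4-iodo-2-(2-methylbut-3-en-2-yl)phenol F8, which is silylated (t-BuMe2SiOTf, 2,6-lutidine) to its tert-butyldimethylsilyl ether F9.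
- B-alkyl Suzuki–Miyaura coupling of 15 at the C–I bond of F9, under the conditions of step 10, gives the bromoarene F10.
- Pyridinium p-toluenesulfonate in MeOH removes only the triethylsilyl group to give the secondary alcohol F11.
- Palladium-catalysed intramolecular aryl ether formation (Pd(OAc)2, 2-(di-tert-butylphosphino)-1,1'-binaphthyl, Cs2CO3, toluene, 70 °C) closes ring C at C8a with retention at C2 to give the bis-silyl ether of kazinol H F12.
- Bu4NF then gives 20.

**Step 12.** Under the basic fluoride conditions the conjugate addition is reversible and may settle at the wrong β-carbon, and the free ring B phenoxide may add to the dienone of another molecule. In the acid step, ring D, the C6 side chain or the benzylic C2–O bond may suffer. The fallback sets out from 17 and returns at 20. Pyridinium p-toluenesulfonate in MeOH–CH2Cl2 at 0 °C removes only the triethylsilyl group to give the hydroxy dienone F13 with ring B still silylated. Catalytic camphorsulfonic acid in CH2Cl2 then merges cyclisation of the neutral alcohol with loss of methanol, so that the adduct is aromatised as it forms, giving 5'-O-triisopropylsilyl kazinol H F14. Bu4NF buffered with acetic acid gives 20.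

**Step 8.** Facial selectivity may be poor with this ortho-substituted, electron-rich aldehyde, and uncatalysed background addition would lower the enantiomeric purity. The fallback sets out from 12 and returns at 13. CH2=CHMgBr in THF gives the racemic allylic alcohol F15. Kinetic resolution by Sharpless epoxidation (Ti(OiPr)4, L-(+)-diisopropyl tartrate, t-BuOOH, CH2Cl2, −20 °C) should, by the usual model, consume the R enantiomer faster and leave 13; this costs half of the material.

**Step 4.** Discrimination between the two phenols may be insufficient, which would lead to alkylation at the wrong oxygen or at both. The fallback sets out from 6 and returns at 9, bypassing 8. Both phenols are silylated ((i-Pr)3SiCl, imidazole, DMF) to 2-bromo-4,5-bis[(triisopropylsilyl)oxy]benzaldehyde F16. Cs2CO3 in DMF–H2O at 0 °C removes the silyl group para to the formyl group, the better leaving phenoxide, to give 2-bromo-4-hydroxy-5-[(triisopropylsilyl)oxy]benzaldehyde F17; any silyl migration between the neighbouring oxygens leads to the same phenoxide. Propargylation of F17 with 7 under the conditions of step 4 gives 9.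

## Further compounds

F1 | step 10 | (3S)-3-[2,2-dimethyl-5-(3-methylbut-2-en-1-yl)-8-[(triisopropylsilyl)oxy]-2H-chromen-6-yl]-3-[(triethylsilyl)oxy]propan-1-ol | OCC[C@H](O[Si](CC)(CC)CC)c1cc(O[Si](C(C)C)(C(C)C)C(C)C)c2c(c1CC=C(C)C)C=CC(C)(C)O2
F2 | step 10 | triethyl{[(1S)-3-iodo-1-[2,2-dimethyl-5-(3-methylbut-2-en-1-yl)-8-[(triisopropylsilyl)oxy]-2H-chromen-6-yl]propyl]oxy}silane | ICC[C@H](O[Si](CC)(CC)CC)c1cc(O[Si](C(C)C)(C(C)C)C(C)C)c2c(c1CC=C(C)C)C=CC(C)(C)O2
F3 | step 10 | 4-iodo-2-(2-methylbut-3-en-2-yl)phenyl acetate | C=CC(C)(C)c1cc(I)ccc1OC(C)=O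
F4 | step 10 | [(3S)-3-[2,2-dimethyl-5-(3-methylbut-2-en-1-yl)-8-[(triisopropylsilyl)oxy]-2H-chromen-6-yl]-3-[(triethylsilyl)oxy]propyl]zinc iodide | I[Zn]CC[C@H](O[Si](CC)(CC)CC)c1cc(O[Si](C(C)C)(C(C)C)C(C)C)c2c(c1CC=C(C)C)C=CC(C)(C)O2
F5 | step 10 | 4-[(3S)-3-[2,2-dimethyl-5-(3-methylbut-2-en-1-yl)-8-[(triisopropylsilyl)oxy]-2H-chromen-6-yl]-3-[(triethylsilyl)oxy]propyl]-2-(2-methylbut-3-en-2-yl)phenyl acetate | C=CC(C)(C)c1cc(CC[C@H](O[Si](CC)(CC)CC)c2cc(O[Si](C(C)C)(C(C)C)C(C)C)c3c(c2CC=C(C)C)C=CC(C)(C)O3)ccc1OC(C)=O
F6 | step 11 | 3-bromo-4-iodophenol (commercial) | Oc1ccc(I)c(Br)c1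
F7 | step 11 | 2-bromo-1-iodo-4-[(3-methylbut-2-en-1-yl)oxy]benzene | CC(C)=CCOc1ccc(I)c(Br)c1
F8 | step 11 | 5-bromo-4-iodo-2-(2-methylbut-3-en-2-yl)phenol | C=CC(C)(C)c1cc(I)c(Br)cc1O
F9 | step 11 | [5-bromo-4-iodo-2-(2-methylbut-3-en-2-yl)phenoxy](tert-butyl)dimethylsilane | C=CC(C)(C)c1cc(I)c(Br)cc1O[Si](C)(C)C(C)(C)C
F10 | step 11 | {2-bromo-4-[(tert-butyldimethylsilyl)oxy]-5-(2-methylbut-3-en-2-yl)phenyl} coupled product, (3S)-3-(ring B aryl)-3-[(triethylsilyl)oxy]propyl at C1 | C=CC(C)(C)c1cc(CC[C@H](O[Si](CC)(CC)CC)c2cc(O[Si](C(C)C)(C(C)C)C(C)C)c3c(c2CC=C(C)C)C=CC(C)(C)O3)c(Br)cc1O[Si](C)(C)C(C)(C)C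
F11 | step 11 | (1S)-3-[2-bromo-4-[(tert-butyldimethylsilyl)oxy]-5-(2-methylbut-3-en-2-yl)phenyl]-1-[2,2-dimethyl-5-(3-methylbut-2-en-1-yl)-8-[(triisopropylsilyl)oxy]-2H-chromen-6-yl]propan-1-ol | C=CC(C)(C)c1cc(CC[C@H](O)c2cc(O[Si](C(C)C)(C(C)C)C(C)C)c3c(c2CC=C(C)C)C=CC(C)(C)O3)c(Br)cc1O[Si](C)(C)C(C)(C)C
F12 | step 11 | 7-O-tert-butyldimethylsilyl-5'-O-triisopropylsilyl kazinol H | C=CC(C)(C)c1cc2c(cc1O[Si](C)(C)C(C)(C)C)O[C@H](c1cc(O[Si](C(C)C)(C(C)C)C(C)C)c3c(c1CC=C(C)C)C=CC(C)(C)O3)CC2
F13 | step 12 | 4-[(3S)-3-hydroxy-3-[2,2-dimethyl-5-(3-methylbut-2-en-1-yl)-8-[(triisopropylsilyl)oxy]-2H-chromen-6-yl]propyl]-4-methoxy-2-(2-methylbut-3-en-2-yl)cyclohexa-2,5-dien-1-one | C=CC(C)(C)C1=CC(OC)(CC[C@H](O)c2cc(O[Si](C(C)C)(C(C)C)C(C)C)c3c(c2CC=C(C)C)C=CC(C)(C)O3)C=CC1=O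
F14 | step 12 | 5'-O-triisopropylsilyl kazinol H | C=CC(C)(C)c1cc2c(cc1O)O[C@H](c1cc(O[Si](C(C)C)(C(C)C)C(C)C)c3c(c1CC=C(C)C)C=CC(C)(C)O3)CC2
F15 | step 8 | racemic 1-[2,2-dimethyl-5-(3-methylbut-2-en-1-yl)-8-[(triisopropylsilyl)oxy]-2H-chromen-6-yl]prop-2-en-1-ol | C=CC(O)c1cc(O[Si](C(C)C)(C(C)C)C(C)C)c2c(c1CC=C(C)C)C=CC(C)(C)O2
F16 | step 4 | 2-bromo-4,5-bis[(triisopropylsilyl)oxy]benzaldehyde | O=Cc1cc(O[Si](C(C)C)(C(C)C)C(C)C)c(O[Si](C(C)C)(C(C)C)C(C)C)cc1Br
F17 | step 4 | 2-bromo-4-hydroxy-5-[(triisopropylsilyl)oxy]benzaldehyde | O=Cc1cc(O[Si](C(C)C)(C(C)C)C(C)C)c(O)cc1Br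
A1 | alternative 1 | (S)-diazo dienone with ethynyl ether at C2, 5'-O-tert-butyldimethylsilyl | C=CC(C)(C)/C=C/C(=O)C(=[N+]=[N-])CC[C@H](OC#C)c1cc(O[Si](C)(C)C(C)(C)C)c2c(c1CC=C(C)C)C=CC(C)(C)O2
A2 | alternative 1 | 5'-O-tert-butyldimethylsilyl kazinol H | C=CC(C)(C)c1cc2c(cc1O)O[C@H](c1cc(O[Si](C)(C)C(C)(C)C)c3c(c1CC=C(C)C)C=CC(C)(C)O3)CC2
A3 | alternative 2 | prenyl (2S)-2-aryl-7-oxo-hexahydrochromene-6-carboxylate (C4a and C6 unassigned) | CC(C)=CCOC(=O)C1CC2CC[C@@H](c3cc(O[Si](C)(C)C(C)(C)C)c4c(c3CC=C(C)C)C=CC(C)(C)O4)OC2=CC1=O
A4 | alternative 2 | (2S)-2-aryl-6-(1,1-dimethylallyl)-hexahydrochromen-7-one (C4a and C6 unassigned) | C=CC(C)(C)C1CC2CC[C@@H](c3cc(O[Si](C)(C)C(C)(C)C)c4c(c3CC=C(C)C)C=CC(C)(C)O4)OC2=CC1=O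
A5 | alternative 3 | 6-(2-methylbut-3-en-2-yl)-7-[(triisopropylsilyl)oxy]-4H-chromen-4-one | C=CC(C)(C)c1cc2c(cc1O[Si](C(C)C)(C(C)C)C(C)C)OC=CC2=O
A6 | alternative 3 | [2,2-dimethyl-5-(3-methylbut-2-en-1-yl)-8-[(triisopropylsilyl)oxy]-2H-chromen-6-yl]boronic acid | OB(O)c1cc(O[Si](C(C)C)(C(C)C)C(C)C)c2c(c1CC=C(C)C)C=CC(C)(C)O2
A7 | alternative 3 | (2S)-flavanone, bis-triisopropylsilyl ether | C=CC(C)(C)c1cc2c(cc1O[Si](C(C)C)(C(C)C)C(C)C)O[C@H](c1cc(O[Si](C(C)C)(C(C)C)C(C)C)c3c(c1CC=C(C)C)C=CC(C)(C)O3)CC2=O
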